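**Retrosynthetic overview**
1. Target 38 ← bis-TBS/13-O-(2-naphthylmethyl) butenolide 35: the last steps swap the two silyl ethers for acetates and free C13–OH with DDQ.
2. Ring B (butenolide, formed second) ← intramolecular Horner–Wadsworth–Emmons closure of a C6 phosphonoacetate (bringing C11–C13) onto a C7 ketone of ring A.
3. Ring A (ten-membered carbocycle, formed first) ← NiCl2/CrCl2 closure of the C9–C10 bond in (Z)-vinyl iodide aldehyde 18; C9 is then set by oxidation and CBS reduction.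
4. Seco chain ← key fragment union: Brown γ-alkoxyallylboration of enal 9 (fragment 1, C1–C6 and C10) with allyl MOM ether 11 (fragment 2, C7–C9), forming C6–C7 and setting C6.
5. Enal 9 ← ethyl 3-methyl-4-oxobut-2-enoate by Brown allylation (sets C3), alkene cleavage and Stork–Zhao olefination (Z C1=C10).

Assumption: germacrane numbering is used for ring positions (C1=C10 Z, C4=C5 E, C7=C11, lactone C12–O–C6, C13 = CH2OH, acetates on C3 and C9), which makes the target the (3S,6R,9S) isomer. Abbreviations: TBS = tert-butyldimethylsilyl, PMB = 4-methoxybenzyl, MOM = methoxymethyl, NAP = naphthalen-2-ylmethyl, Ipc = isopinocampheyl from (+)-α-pinene.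

**Step 1**
Reactants: 1 ethyl (2E)-3-methyl-4-oxobut-2-enoate
Product: 3 ethyl (2E,4S)-4-hydroxy-3-methylhepta-2,6-dienoate, via borinate ester 2 (not isolated)
Conditions: (−)-Ipc2BOMe, allylMgBr, Et2O, 0 °C to rt; then 1, −78 °C; NaBO3·4H2O, THF/H2O, rt
Reagents that add atoms: allylmagnesium bromide, C=CC[Mg]Br
Why: Brown allylboration through a closed chair transition state; the (+)-α-pinene-derived reagent attacks the si face of the aldehyde and gives the (4S) carbinol (future C3), while the ester is untouched at −78 °C.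

**Step 2**
Reactants: 3 ethyl (2E,4S)-4-hydroxy-3-methylhepta-2,6-dienoate
Product: 4 ethyl (2E,4S)-4-[(tert-butyldimethylsilyl)oxy]-3-methylhepta-2,6-dienoate
Conditions: TBSOTf, 2,6-lutidine, CH2Cl2, −78 to 0 °C
Reagents that add atoms: tert-butyldimethylsilyl trifluoromethanesulfonate, CC(C)(C)[Si](C)(C)OS(=O)(=O)C(F)(F)F
Why: Silyl triflate silylation of a secondary allylic alcohol is fast and leaves the stereocentre untouched.

**Step 3**
Reactants: 4 ethyl (2E,4S)-4-[(tert-butyldimethylsilyl)oxy]-3-methylhepta-2,6-dienoate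
Product: 6 ethyl (2E,4S)-4-[(tert-butyldimethylsilyl)oxy]-3-methyl-6-oxohex-2-enoate, via vicinal diol 5 (not isolated)
Conditions: OsO4 (2 mol %), NaIO4, 2,6-lutidine, dioxane/H2O 3:1, rt
Reagents that add atoms: osmium tetroxide OsO4, O=[Os](=O)(=O)=O (delivers the carbonyl oxygen; re-formed by sodium periodate NaIO4, [Na+].[O-]I(=O)(=O)=O)
Why: Lemieux–Johnson cleavage; OsO4 dihydroxylates the electron-rich terminal alkene much faster than the conjugated trisubstituted enoate, and NaIO4 cleaves the diol to the aldehyde.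

**Step 4**
Reactants: 6 ethyl (2E,4S)-4-[(tert-butyldimethylsilyl)oxy]-3-methyl-6-oxohex-2-enoate
Product: 7 ethyl (2E,4S,6Z)-4-[(tert-butyldimethylsilyl)oxy]-7-iodo-3-methylocta-2,6-dienoate
Conditions: EtPPh3I, n-BuLi, THF, rt; I2, −78 °C; NaN(SiMe3)2, −20 °C; then 6, −78 °C to rt
Reagents that add atoms: ethyltriphenylphosphonium iodide, CC[P+](c1ccccc1)(c1ccccc1)c1ccccc1.[I-]; iodine, II
Why: Stork–Zhao olefination; the α-iodo ylide reacts under kinetic control through a cis-oxaphosphetane and gives the (Z)-2-iodoalkene (iodine cis to the chain), which fixes the later C1=C10 geometry.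

**Step 5**
Reactants: 7 ethyl (2E,4S,6Z)-4-[(tert-butyldimethylsilyl)oxy]-7-iodo-3-methylocta-2,6-dienoate
Product: 8 (2E,4S,6Z)-4-[(tert-butyldimethylsilyl)oxy]-7-iodo-3-methylocta-2,6-dien-1-ol
Conditions: iBu2AlH (2.5 equiv), CH2Cl2, −78 °C; aq. KNaC4H4O6
Reagents that add atoms: none
Why: 1,2-Reduction of the enoate by iBu2AlH gives the allylic alcohol; vinyl iodide and silyl ether are inert at −78 °C.

**Step 6**
Reactants: 8 (2E,4S,6Z)-4-[(tert-butyldimethylsilyl)oxy]-7-iodo-3-methylocta-2,6-dien-1-ol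
Product: 9 (2E,4S,6Z)-4-[(tert-butyldimethylsilyl)oxy]-7-iodo-3-methylocta-2,6-dienal
Conditions: MnO2, CH2Cl2, rt
Reagents that add atoms: none
Why: MnO2 oxidises only the allylic alcohol and keeps the E geometry.

**Step 7**
Reactants: 10 prop-2-en-1-ol
Product: 11 3-(methoxymethoxy)prop-1-ene
Conditions: MOMCl, iPr2NEt, CH2Cl2, 0 °C to rt
Reagents that add atoms: chloromethyl methyl ether, COCCl
Why: Simple O-alkylation (MOM protection) of a primary alcohol with the reactive chloromethyl ether.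

**Step 8**
Reactants: 9 (2E,4S,6Z)-4-[(tert-butyldimethylsilyl)oxy]-7-iodo-3-methylocta-2,6-dienal; 11 3-(methoxymethoxy)prop-1-ene
Product: 14 (3R,4R,5E,7S,9Z)-7-[(tert-butyldimethylsilyl)oxy]-10-iodo-3-(methoxymethoxy)-6-methylundeca-1,5,9-trien-4-ol, via alkoxyallylborane 12 (not isolated), via borinate ester 13 (not isolated)
Conditions: 11, s-BuLi, THF, −78 °C; (−)-Ipc2BOMe; BF3·OEt2; then 9, −78 °C; NaOH, H2O2, 0 °C to rt
Reagents that add atoms: none
Why: Brown γ-alkoxyallylboration (the key fragment union): the (Z)-boron reagent reacts through a chair transition state to give the syn 3,4-relationship, and the (+)-α-pinene-derived Ipc groups direct si-face attack, which sets the (4R) carbinol (future C6) under reagent control with the remote C7 centre not interfering.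

**Step 9**
Reactants: 14 (3R,4R,5E,7S,9Z)-7-[(tert-butyldimethylsilyl)oxy]-10-iodo-3-(methoxymethoxy)-6-methylundeca-1,5,9-trien-4-ol
Product: 15 (3R,4R,5E,7S,9Z)-7-[(tert-butyldimethylsilyl)oxy]-10-iodo-3-(methoxymethoxy)-4-[(4-methoxybenzyl)oxy]-6-methylundeca-1,5,9-triene
Conditions: NaH, PMBCl, Bu4NI (cat.), DMF, 0 °C to rt
Reagents that add atoms: 4-methoxybenzyl chloride, COc1ccc(CCl)cc1
Why: Williamson etherification of the alkoxide; the vinyl iodide, silyl ether and MOM ether tolerate NaH.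

**Step 10**
Reactants: 15 (3R,4R,5E,7S,9Z)-7-[(tert-butyldimethylsilyl)oxy]-10-iodo-3-(methoxymethoxy)-4-[(4-methoxybenzyl)oxy]-6-methylundeca-1,5,9-triene
Product: 17 (3R,4R,5E,7S,9Z)-7-[(tert-butyldimethylsilyl)oxy]-10-iodo-3-(methoxymethoxy)-4-[(4-methoxybenzyl)oxy]-6-methylundeca-5,9-dien-1-ol, via alkyl-9-BBN adduct 16 (not isolated)
Conditions: 9-BBN, THF, 0 °C to rt; NaOH, H2O2, 0 °C
Reagents that add atoms: hydrogen peroxide, OO
Why: Brown hydroboration–oxidation; 9-BBN adds anti-Markovnikov to the only monosubstituted alkene and ignores the trisubstituted alkene and the vinyl iodide.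

**Step 11**
Reactants: 17 (3R,4R,5E,7S,9Z)-7-[(tert-butyldimethylsilyl)oxy]-10-iodo-3-(methoxymethoxy)-4-[(4-methoxybenzyl)oxy]-6-methylundeca-5,9-dien-1-ol
Product: 18 (3R,4R,5E,7S,9Z)-7-[(tert-butyldimethylsilyl)oxy]-10-iodo-3-(methoxymethoxy)-4-[(4-methoxybenzyl)oxy]-6-methylundeca-5,9-dienal
Conditions: Dess–Martin periodinane, NaHCO3, CH2Cl2, 0 °C to rt
Reagents that add atoms: none
Why: Buffered Dess–Martin oxidation gives the β-alkoxy aldehyde without β-elimination or epimerisation.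

**Step 12**
Reactants: 18 (3R,4R,5E,7S,9Z)-7-[(tert-butyldimethylsilyl)oxy]-10-iodo-3-(methoxymethoxy)-4-[(4-methoxybenzyl)oxy]-6-methylundeca-5,9-dienal
Product: 20 (2Z,5S,6E,8R,9R)-5-[(tert-butyldimethylsilyl)oxy]-9-(methoxymethoxy)-8-[(4-methoxybenzyl)oxy]-2,6-dimethylcyclodeca-2,6-dien-1-ol (mixture of C1 epimers), via alkenylchromium dichloride 19 (not isolated)
Conditions: CrCl2 (10 equiv), NiCl2 (10 mol %), DMSO/THF 3:1, 0.003 M, rt
Reagents that add atoms: none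
Why: Nozaki–Hiyama–Kishi macrocyclisation; zerovalent nickel inserts into the carbon–iodine bond and passes the alkenyl group to trivalent chromium, which adds only to the aldehyde with retention of the Z geometry, and the uncontrolled new carbinol is corrected in steps 13 and 14.

**Step 13**
Reactants: 20 (2Z,5S,6E,8R,9R)-5-[(tert-butyldimethylsilyl)oxy]-9-(methoxymethoxy)-8-[(4-methoxybenzyl)oxy]-2,6-dimethylcyclodeca-2,6-dien-1-ol (mixture of C1 epimers)
Product: 21 (2Z,5S,6E,8R,9R)-5-[(tert-butyldimethylsilyl)oxy]-9-(methoxymethoxy)-8-[(4-methoxybenzyl)oxy]-2,6-dimethylcyclodeca-2,6-dien-1-one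
Conditions: Dess–Martin periodinane, NaHCO3, CH2Cl2, rt
Reagents that add atoms: none
Why: Dess–Martin oxidation converges both epimers on one (Z)-enone and removes the uncontrolled stereocentre.

**Step 14**
Reactants: 21 (2Z,5S,6E,8R,9R)-5-[(tert-butyldimethylsilyl)oxy]-9-(methoxymethoxy)-8-[(4-methoxybenzyl)oxy]-2,6-dimethylcyclodeca-2,6-dien-1-one
Product: 22 (1S,2Z,5S,6E,8R,9R)-5-[(tert-butyldimethylsilyl)oxy]-9-(methoxymethoxy)-8-[(4-methoxybenzyl)oxy]-2,6-dimethylcyclodeca-2,6-dien-1-ol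
Conditions: (R)-2-methyl-CBS-oxazaborolidine [(R)-1-methyl-3,3-diphenyltetrahydro-1H,3H-pyrrolo[1,2-c][1,3,2]oxazaborole] (20 mol %), catecholborane, toluene, −78 °C
Reagents that add atoms: none
Why: Corey–Bakshi–Shibata reduction; with the α-methylalkenyl group as the large substituent the (R)-catalyst delivers hydride to give the (1S) allylic alcohol (C9 of the target) under reagent control, and catecholborane at −78 °C does not hydroborate the alkenes.

**Step 15**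
Reactants: 22 (1S,2Z,5S,6E,8R,9R)-5-[(tert-butyldimethylsilyl)oxy]-9-(methoxymethoxy)-8-[(4-methoxybenzyl)oxy]-2,6-dimethylcyclodeca-2,6-dien-1-ol
Product: 23 (1S,2Z,5S,6E,8R,9R)-1,5-bis[(tert-butyldimethylsilyl)oxy]-9-(methoxymethoxy)-8-[(4-methoxybenzyl)oxy]-2,6-dimethylcyclodeca-2,6-diene
Conditions: TBSOTf, 2,6-lutidine, CH2Cl2, −78 to 0 °C
Reagents that add atoms: tert-butyldimethylsilyl trifluoromethanesulfonate, CC(C)(C)[Si](C)(C)OS(=O)(=O)C(F)(F)F
Why: Silylation keeps the C9 oxygen as a poor leaving group, so the later β-oxy ketone cannot eliminate as a β-acetoxy ketone would.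

**Step 16**
Reactants: 23 (1S,2Z,5S,6E,8R,9R)-1,5-bis[(tert-butyldimethylsilyl)oxy]-9-(methoxymethoxy)-8-[(4-methoxybenzyl)oxy]-2,6-dimethylcyclodeca-2,6-diene
Product: 24 (1S,2Z,5S,6E,8R,9R)-1,5-bis[(tert-butyldimethylsilyl)oxy]-9-(methoxymethoxy)-2,6-dimethylcyclodeca-2,6-dien-8-ol (ring numbered as in 22)
Conditions: DDQ, CH2Cl2/aq. NaH2PO4–Na2HPO4 (pH 7) 10:1, 0 °C to rt
Reagents that add atoms: none
Why: Oxidative PMB cleavage by DDQ (electron transfer from the electron-rich benzyl ether) is orthogonal to the silyl and MOM ethers.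

**Step 17**
Reactants: 25 allyl 2-(diethoxyphosphoryl)acetate
Product: 27 allyl 2-(diethoxyphosphoryl)prop-2-enoate, via allyloxy adduct 26 (not isolated)
Conditions: (CH2O)n, piperidine (cat.), allyl alcohol, 80 °C; then TsOH·H2O (cat.), toluene, reflux (Dean–Stark)
Reagents that add atoms: paraformaldehyde (formaldehyde), C=O
Why: Knoevenagel/Mannich-type methylenation; amine-mediated hydroxymethylation and alcohol addition give adduct 26, and acid-catalysed β-elimination with removal of allyl alcohol gives the 2-phosphonoacrylate.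

**Step 18**
Reactants: 27 allyl 2-(diethoxyphosphoryl)prop-2-enoate; 28 naphthalen-2-ylmethanol
Product: 29 allyl 2-(diethoxyphosphoryl)-3-(naphthalen-2-ylmethoxy)propanoate (racemic)
Conditions: KOtBu (10 mol %), THF, 0 °C
Reagents that add atoms: none
Why: Oxa-Michael addition; the doubly activated acrylate takes up the alkoxide rapidly under catalytic base, and the new centre is destroyed later.

**Step 19**
Reactants: 29 allyl 2-(diethoxyphosphoryl)-3-(naphthalen-2-ylmethoxy)propanoate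
Product: 30 2-(diethoxyphosphoryl)-3-(naphthalen-2-ylmethoxy)propanoic acid
Conditions: Pd(PPh3)4 (5 mol %), morpholine, THF, rt; then 1 M HCl wash
Reagents that add atoms: none
Why: Tsuji–Trost deallylation with zerovalent palladium and morpholine as allyl acceptor frees the acid under near-neutral conditions, avoiding retro-Michael loss of the ether.

**Step 20**
Reactants: 24 (1S,2Z,5S,6E,8R,9R)-1,5-bis[(tert-butyldimethylsilyl)oxy]-9-(methoxymethoxy)-2,6-dimethylcyclodeca-2,6-dien-8-ol; 30 2-(diethoxyphosphoryl)-3-(naphthalen-2-ylmethoxy)propanoic acid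
Product: 31 (1S,2Z,5S,6E,8R,9R)-1,5-bis[(tert-butyldimethylsilyl)oxy]-9-(methoxymethoxy)-2,6-dimethylcyclodeca-2,6-dien-8-yl 2-(diethoxyphosphoryl)-3-(naphthalen-2-ylmethoxy)propanoate (ring numbered as in 22; epimers at the phosphonate carbon)
Conditions: EDC·HCl, 4-(dimethylamino)pyridine (cat.), CH2Cl2, 0 °C to rt
Reagents that add atoms: none
Why: Steglich-type carbodiimide esterification of the C6 alcohol; no ring stereocentre is touched and the phosphonate-carbon epimers converge in step 23.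

**Step 21**
Reactants: 31 the phosphonoacetate ester from step 20
Product: 33 (1S,2Z,5S,6E,8R,9R)-1,5-bis[(tert-butyldimethylsilyl)oxy]-9-hydroxy-2,6-dimethylcyclodeca-2,6-dien-8-yl 2-(diethoxyphosphoryl)-3-(naphthalen-2-ylmethoxy)propanoate, via bromomethyl ether 32 (not isolated)
Conditions: Me2BBr (3 equiv), CH2Cl2, −78 °C; then THF/aq. NaHCO3, −78 to 0 °C
Reagents that add atoms: none
Why: Guindon MOM cleavage; Me2BBr converts the acetal into a bromomethyl ether that hydrolyses on the cold bicarbonate quench, while silyl ethers, the NAP ether and the esters survive at −78 °C and the cold quench limits 1,2-acyl migration.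

**Step 22**
Reactants: 33 the C7 alcohol from step 21
Product: 34 (1S,2Z,5S,6E,8R)-1,5-bis[(tert-butyldimethylsilyl)oxy]-2,6-dimethyl-9-oxocyclodeca-2,6-dien-8-yl 2-(diethoxyphosphoryl)-3-(naphthalen-2-ylmethoxy)propanoate (ring numbered as in 22)
Conditions: Dess–Martin periodinane, NaHCO3, CH2Cl2, 0 °C
Reagents that add atoms: none
Why: Buffered Dess–Martin oxidation gives the α-acyloxy ketone under non-basic conditions; it is used at once, so the labile C6 centre is not exposed to base.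

**Step 23**
Reactants: 34 the keto phosphonate from step 22
Product: 35 (3S,6R,9S)-3,9-bis[(tert-butyldimethylsilyl)oxy]-13-(naphthalen-2-ylmethoxy)germacra-1(10)Z,4E,7(11)-trien-12,6-olide
Conditions: LiCl, iPr2NEt, MeCN, 0 °C to rt
Reagents that add atoms: none
Why: Intramolecular Horner–Wadsworth–Emmons reaction under Masamune–Roush conditions; only the lithium-chelated phosphonate is deprotonated, five-ring closure onto the ketone outruns loss of the β-alkoxide, and the weak amine base spares C6 and the β-silyloxy ketone.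

**Step 24**
Reactants: 35 the bis-TBS butenolide from step 23
Product: 36 (3S,6R,9S)-3,9-dihydroxy-13-(naphthalen-2-ylmethoxy)germacra-1(10)Z,4E,7(11)-trien-12,6-olide
Conditions: HF·pyridine, pyridine, THF, 0 °C to rt
Reagents that add atoms: none
Why: Buffered acidic fluoride removes both secondary silyl ethers without touching the NAP ether or the base-sensitive butenolide.

**Step 25**
Reactants: 36 the diol from step 24
Product: 37 (3S,6R,9S)-3,9-diacetoxy-13-(naphthalen-2-ylmethoxy)germacra-1(10)Z,4E,7(11)-trien-12,6-olide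
Conditions: Ac2O, pyridine, 4-(dimethylamino)pyridine (cat.), CH2Cl2, 0 °C to rt
Reagents that add atoms: acetic anhydride, CC(=O)OC(C)=O
Why: Standard acylation of the two allylic alcohols with retention; the base is too weak to epimerise C6.

**Step 26**
Reactants: 37 the diacetate from step 25
Product: 38 (3S,6R,9S)-3,9-diacetoxy-13-hydroxygermacra-1(10)Z,4E,7(11)-trien-12,6-olide (CNP0328753.1)
Conditions: DDQ, CH2Cl2/aq. NaH2PO4–Na2HPO4 (pH 7) 10:1, rt
Reagents that add atoms: none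
Why: Oxidative cleavage of the 2-naphthylmethyl ether by DDQ is neutral and leaves the acetates, trisubstituted alkenes and butenolide intact.

**Compound list**
1 | ethyl (2E)-3-methyl-4-oxobut-2-enoate | CCOC(=O)/C=C(\C)C=O | starting material
2 | O-(diisopinocampheylboryl) borinate ester of 3 | CCOC(=O)/C=C(\C)[C@H](CC=C)OB([C@@H]1C[C@@H]2C[C@H]([C@H]1C)C2(C)C)[C@@H]1C[C@@H]2C[C@H]([C@H]1C)C2(C)C | intermediate
3 | ethyl (2E,4S)-4-hydroxy-3-methylhepta-2,6-dienoate | CCOC(=O)/C=C(\C)[C@@H](O)CC=C | intermediate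
4 | ethyl (2E,4S)-4-[(tert-butyldimethylsilyl)oxy]-3-methylhepta-2,6-dienoate | CCOC(=O)/C=C(\C)[C@@H](O[Si](C)(C)C(C)(C)C)CC=C | intermediate
5 | ethyl (2E,4S)-4-[(tert-butyldimethylsilyl)oxy]-6,7-dihydroxy-3-methylhept-2-enoate (C6 epimers) | CCOC(=O)/C=C(\C)[C@@H](O[Si](C)(C)C(C)(C)C)CC(O)CO | intermediate
6 | ethyl (2E,4S)-4-[(tert-butyldimethylsilyl)oxy]-3-methyl-6-oxohex-2-enoate | CCOC(=O)/C=C(\C)[C@@H](O[Si](C)(C)C(C)(C)C)CC=O | intermediate
7 | ethyl (2E,4S,6Z)-4-[(tert-butyldimethylsilyl)oxy]-7-iodo-3-methylocta-2,6-dienoate | CCOC(=O)/C=C(\C)[C@@H](O[Si](C)(C)C(C)(C)C)C/C=C(\I)C | intermediate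
8 | (2E,4S,6Z)-4-[(tert-butyldimethylsilyl)oxy]-7-iodo-3-methylocta-2,6-dien-1-ol | OC/C=C(\C)[C@@H](O[Si](C)(C)C(C)(C)C)C/C=C(\I)C | intermediate
9 | (2E,4S,6Z)-4-[(tert-butyldimethylsilyl)oxy]-7-iodo-3-methylocta-2,6-dienal | O=C/C=C(\C)[C@@H](O[Si](C)(C)C(C)(C)C)C/C=C(\I)C | intermediate
10 | prop-2-en-1-ol (allyl alcohol) | C=CCO | starting material
11 | 3-(methoxymethoxy)prop-1-ene | C=CCOCOC | intermediate
12 | [(2Z)-3-(methoxymethoxy)prop-2-en-1-yl]diisopinocampheylborane | COCO/C=C\CB([C@@H]1C[C@@H]2C[C@H]([C@H]1C)C2(C)C)[C@@H]1C[C@@H]2C[C@H]([C@H]1C)C2(C)C | intermediate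
13 | O-(diisopinocampheylboryl) borinate ester of 14 | C=C[C@@H](OCOC)[C@H](OB([C@@H]1C[C@@H]2C[C@H]([C@H]1C)C2(C)C)[C@@H]1C[C@@H]2C[C@H]([C@H]1C)C2(C)C)/C=C(\C)[C@@H](O[Si](C)(C)C(C)(C)C)C/C=C(\I)C | intermediate
14 | (3R,4R,5E,7S,9Z)-7-[(tert-butyldimethylsilyl)oxy]-10-iodo-3-(methoxymethoxy)-6-methylundeca-1,5,9-trien-4-ol | C=C[C@@H](OCOC)[C@H](O)/C=C(\C)[C@@H](O[Si](C)(C)C(C)(C)C)C/C=C(\I)C | intermediate
15 | (3R,4R,5E,7S,9Z)-7-[(tert-butyldimethylsilyl)oxy]-10-iodo-3-(methoxymethoxy)-4-[(4-methoxybenzyl)oxy]-6-methylundeca-1,5,9-triene | C=C[C@@H](OCOC)[C@H](OCc1ccc(OC)cc1)/C=C(\C)[C@@H](O[Si](C)(C)C(C)(C)C)C/C=C(\I)C | intermediate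
16 | B-alkyl-9-borabicyclo[3.3.1]nonane adduct of 15 (boron on C1) | C1CC2CCCC(C1)B2CC[C@@H](OCOC)[C@H](OCc1ccc(OC)cc1)/C=C(\C)[C@@H](O[Si](C)(C)C(C)(C)C)C/C=C(\I)C | intermediate
17 | (3R,4R,5E,7S,9Z)-7-[(tert-butyldimethylsilyl)oxy]-10-iodo-3-(methoxymethoxy)-4-[(4-methoxybenzyl)oxy]-6-methylundeca-5,9-dien-1-ol | OCC[C@@H](OCOC)[C@H](OCc1ccc(OC)cc1)/C=C(\C)[C@@H](O[Si](C)(C)C(C)(C)C)C/C=C(\I)C | intermediate
18 | (3R,4R,5E,7S,9Z)-7-[(tert-butyldimethylsilyl)oxy]-10-iodo-3-(methoxymethoxy)-4-[(4-methoxybenzyl)oxy]-6-methylundeca-5,9-dienal | O=CC[C@@H](OCOC)[C@H](OCc1ccc(OC)cc1)/C=C(\C)[C@@H](O[Si](C)(C)C(C)(C)C)C/C=C(\I)C | intermediate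
19 | (Z)-alkenylchromium dichloride derived from 18 (CrCl2 in place of iodine) | O=CC[C@@H](OCOC)[C@H](OCc1ccc(OC)cc1)/C=C(\C)[C@@H](O[Si](C)(C)C(C)(C)C)C/C=C(\[Cr](Cl)Cl)C | intermediate
20 | (2Z,5S,6E,8R,9R)-5-[(tert-butyldimethylsilyl)oxy]-9-(methoxymethoxy)-8-[(4-methoxybenzyl)oxy]-2,6-dimethylcyclodeca-2,6-dien-1-ol (mixture of C1 epimers) | OC1C[C@@H](OCOC)[C@H](OCc2ccc(OC)cc2)/C=C(\C)[C@@H](O[Si](C)(C)C(C)(C)C)C/C=C\1C | intermediate
21 | (2Z,5S,6E,8R,9R)-5-[(tert-butyldimethylsilyl)oxy]-9-(methoxymethoxy)-8-[(4-methoxybenzyl)oxy]-2,6-dimethylcyclodeca-2,6-dien-1-one | O=C1C[C@@H](OCOC)[C@H](OCc2ccc(OC)cc2)/C=C(\C)[C@@H](O[Si](C)(C)C(C)(C)C)C/C=C\1C | intermediate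
22 | (1S,2Z,5S,6E,8R,9R)-5-[(tert-butyldimethylsilyl)oxy]-9-(methoxymethoxy)-8-[(4-methoxybenzyl)oxy]-2,6-dimethylcyclodeca-2,6-dien-1-ol | O[C@H]1C[C@@H](OCOC)[C@H](OCc2ccc(OC)cc2)/C=C(\C)[C@@H](O[Si](C)(C)C(C)(C)C)C/C=C\1C | intermediate
23 | (1S,2Z,5S,6E,8R,9R)-1,5-bis[(tert-butyldimethylsilyl)oxy]-9-(methoxymethoxy)-8-[(4-methoxybenzyl)oxy]-2,6-dimethylcyclodeca-2,6-diene | CC(C)(C)[Si](C)(C)O[C@H]1C[C@@H](OCOC)[C@H](OCc2ccc(OC)cc2)/C=C(\C)[C@@H](O[Si](C)(C)C(C)(C)C)C/C=C\1C | intermediate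
24 | (1S,2Z,5S,6E,8R,9R)-1,5-bis[(tert-butyldimethylsilyl)oxy]-9-(methoxymethoxy)-2,6-dimethylcyclodeca-2,6-dien-8-ol (ring numbered as in 22) | CC(C)(C)[Si](C)(C)O[C@H]1C[C@@H](OCOC)[C@H](O)/C=C(\C)[C@@H](O[Si](C)(C)C(C)(C)C)C/C=C\1C | intermediate
25 | allyl 2-(diethoxyphosphoryl)acetate | CCOP(=O)(CC(=O)OCC=C)OCC | starting material
26 | allyl 3-(allyloxy)-2-(diethoxyphosphoryl)propanoate | CCOP(=O)(OCC)C(COCC=C)C(=O)OCC=C | intermediate
27 | allyl 2-(diethoxyphosphoryl)prop-2-enoate | CCOP(=O)(OCC)C(=C)C(=O)OCC=C | intermediate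
28 | naphthalen-2-ylmethanol | OCc1ccc2ccccc2c1 | starting material
29 | allyl 2-(diethoxyphosphoryl)-3-(naphthalen-2-ylmethoxy)propanoate (racemic) | CCOP(=O)(OCC)C(COCc1ccc2ccccc2c1)C(=O)OCC=C | intermediate
30 | 2-(diethoxyphosphoryl)-3-(naphthalen-2-ylmethoxy)propanoic acid (racemic) | CCOP(=O)(OCC)C(COCc1ccc2ccccc2c1)C(O)=O | intermediate
31 | (1S,2Z,5S,6E,8R,9R)-1,5-bis[(tert-butyldimethylsilyl)oxy]-9-(methoxymethoxy)-2,6-dimethylcyclodeca-2,6-dien-8-yl 2-(diethoxyphosphoryl)-3-(naphthalen-2-ylmethoxy)propanoate | CC(C)(C)[Si](C)(C)O[C@H]1C[C@@H](OCOC)[C@H](OC(=O)C(COCc2ccc3ccccc3c2)P(=O)(OCC)OCC)/C=C(\C)[C@@H](O[Si](C)(C)C(C)(C)C)C/C=C\1C | intermediate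
32 | 9-O-(bromomethyl) ether corresponding to 31 (OCH2Br in place of OMOM) | CC(C)(C)[Si](C)(C)O[C@H]1C[C@@H](OCBr)[C@H](OC(=O)C(COCc2ccc3ccccc3c2)P(=O)(OCC)OCC)/C=C(\C)[C@@H](O[Si](C)(C)C(C)(C)C)C/C=C\1C | intermediate
33 | (1S,2Z,5S,6E,8R,9R)-1,5-bis[(tert-butyldimethylsilyl)oxy]-9-hydroxy-2,6-dimethylcyclodeca-2,6-dien-8-yl 2-(diethoxyphosphoryl)-3-(naphthalen-2-ylmethoxy)propanoate | CC(C)(C)[Si](C)(C)O[C@H]1C[C@@H](O)[C@H](OC(=O)C(COCc2ccc3ccccc3c2)P(=O)(OCC)OCC)/C=C(\C)[C@@H](O[Si](C)(C)C(C)(C)C)C/C=C\1C | intermediate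
34 | (1S,2Z,5S,6E,8R)-1,5-bis[(tert-butyldimethylsilyl)oxy]-2,6-dimethyl-9-oxocyclodeca-2,6-dien-8-yl 2-(diethoxyphosphoryl)-3-(naphthalen-2-ylmethoxy)propanoate | CC(C)(C)[Si](C)(C)O[C@H]1CC(=O)[C@H](OC(=O)C(COCc2ccc3ccccc3c2)P(=O)(OCC)OCC)/C=C(\C)[C@@H](O[Si](C)(C)C(C)(C)C)C/C=C\1C | intermediate
35 | (3S,6R,9S)-3,9-bis[(tert-butyldimethylsilyl)oxy]-13-(naphthalen-2-ylmethoxy)germacra-1(10)Z,4E,7(11)-trien-12,6-olide | CC(C)(C)[Si](C)(C)O[C@H]1CC2=C(COCc3ccc4ccccc4c3)C(=O)O[C@@H]2/C=C(\C)[C@@H](O[Si](C)(C)C(C)(C)C)C/C=C\1C | intermediate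
36 | (3S,6R,9S)-3,9-dihydroxy-13-(naphthalen-2-ylmethoxy)germacra-1(10)Z,4E,7(11)-trien-12,6-olide | O[C@H]1CC2=C(COCc3ccc4ccccc4c3)C(=O)O[C@@H]2/C=C(\C)[C@@H](O)C/C=C\1C | intermediate
37 | (3S,6R,9S)-3,9-diacetoxy-13-(naphthalen-2-ylmethoxy)germacra-1(10)Z,4E,7(11)-trien-12,6-olide | CC(=O)O[C@H]1CC2=C(COCc3ccc4ccccc4c3)C(=O)O[C@@H]2/C=C(\C)[C@@H](OC(C)=O)C/C=C\1C | intermediate
38 | (3S,6R,9S)-3,9-diacetoxy-13-hydroxygermacra-1(10)Z,4E,7(11)-trien-12,6-olide (CNP0328753.1) | CC(=O)O[C@H]1CC2=C(CO)C(=O)O[C@@H]2/C=C(\C)[C@@H](OC(C)=O)C/C=C\1C | target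

**Totals**
Total step count: 26. Longest linear sequence: 22 steps (steps 1–6, 8–16, 20–26); step 7 and steps 17–19 are side branches.

**Three steps most likely to fail, with fallbacks**

Step 12, the ten-membered ring closure, is the least certain step because the medium ring may form slowly or oligomerise. The fallback sets out from aldehyde 18 and closes the same C9–C10 bond by acylation instead of carbonyl addition. Oxidation with NaClO2/NaH2PO4/2-methylbut-2-ene gives the carboxylic acid F1. Coupling with MeNHOMe·HCl (EDC·HCl, iPr2NEt) gives the N-methoxy-N-methylamide F2. Slow addition of F2 to t-BuLi (2.1 equiv, THF, −90 °C, high dilution) makes the alkenyllithium F3 by iodine–lithium exchange. F3 acylates itself on the amide and gives enone 21 after aqueous work-up, where the route is rejoined.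

Step 14, the CBS reduction, may give poor selectivity if the macrocyclic enone is twisted out of conjugation. The fallback sets out from the epimer mixture 20 and avoids the oxidation–reduction pair. The epimers are separated by chromatography and the (1S) epimer is 22 itself. The (1R) epimer is inverted by a Mitsunobu reaction (PPh3, DIAD, 4-nitrobenzoic acid, toluene, 0 °C) to the (1S) 4-nitrobenzoate F4. Methanolysis (K2CO3, MeOH) then gives 22, where the route is rejoined.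

Step 23, the butenolide closure, may fail through loss of the β-alkoxide from the phosphonate anion or epimerisation at C6. The fallback sets out from alcohol 24 and builds C13 at the acid oxidation level by a Knoevenagel route.
- Esterification with mono-allyl malonate (EDC·HCl, 4-(dimethylamino)pyridine) gives the allyl malonate ester F5.
- Me2BBr at −78 °C cleaves the MOM ether through the bromomethyl ether F6 to the C7 alcohol F7.
- Dess–Martin oxidation gives the keto malonate F8, which closes under piperidinium acetate by intramolecular Knoevenagel condensation to the allyl 13-oate butenolide F9.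
- Pd(PPh3)4/morpholine frees the 13-oic acid F10.
- Isobutyl chloroformate/N-methylmorpholine gives the mixed anhydride F11, and NaBH4 (THF/H2O, −15 °C) reduces it to the 13-alcohol F12.
- 2-(Bromomethyl)naphthalene with Ag2O etherifies F12 to 35, where the route is rejoined.

**Further compounds**
F1 | step 12 | (3R,4R,5E,7S,9Z)-7-[(tert-butyldimethylsilyl)oxy]-10-iodo-3-(methoxymethoxy)-4-[(4-methoxybenzyl)oxy]-6-methylundeca-5,9-dienoic acid | OC(=O)C[C@@H](OCOC)[C@H](OCc1ccc(OC)cc1)/C=C(\C)[C@@H](O[Si](C)(C)C(C)(C)C)C/C=C(\I)C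
F2 | step 12 | N-methoxy-N-methylamide of F1 | CON(C)C(=O)C[C@@H](OCOC)[C@H](OCc1ccc(OC)cc1)/C=C(\C)[C@@H](O[Si](C)(C)C(C)(C)C)C/C=C(\I)C
F3 | step 12 | alkenyllithium from F2 (lithium in place of iodine) | CON(C)C(=O)C[C@@H](OCOC)[C@H](OCc1ccc(OC)cc1)/C=C(\C)[C@@H](O[Si](C)(C)C(C)(C)C)C/C=C(\[Li])C
F4 | step 14 | (1S)-4-nitrobenzoate of 22 | O=C(O[C@H]1C[C@@H](OCOC)[C@H](OCc2ccc(OC)cc2)/C=C(\C)[C@@H](O[Si](C)(C)C(C)(C)C)C/C=C\1C)c1ccc(cc1)[N+](=O)[O-]
F5 | step 23 | 8-O-[3-(allyloxy)-3-oxopropanoyl] ester of 24 | CC(C)(C)[Si](C)(C)O[C@H]1C[C@@H](OCOC)[C@H](OC(=O)CC(=O)OCC=C)/C=C(\C)[C@@H](O[Si](C)(C)C(C)(C)C)C/C=C\1C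
F6 | step 23 | 9-O-(bromomethyl) ether corresponding to F5 | CC(C)(C)[Si](C)(C)O[C@H]1C[C@@H](OCBr)[C@H](OC(=O)CC(=O)OCC=C)/C=C(\C)[C@@H](O[Si](C)(C)C(C)(C)C)C/C=C\1C
F7 | step 23 | 9-hydroxy allyl malonate ester | CC(C)(C)[Si](C)(C)O[C@H]1C[C@@H](O)[C@H](OC(=O)CC(=O)OCC=C)/C=C(\C)[C@@H](O[Si](C)(C)C(C)(C)C)C/C=C\1C
F8 | step 23 | 9-oxo allyl malonate ester | CC(C)(C)[Si](C)(C)O[C@H]1CC(=O)[C@H](OC(=O)CC(=O)OCC=C)/C=C(\C)[C@@H](O[Si](C)(C)C(C)(C)C)C/C=C\1C
F9 | step 23 | allyl (3S,6R,9S)-3,9-bis[(tert-butyldimethylsilyl)oxy]germacra-1(10)Z,4E,7(11)-trien-12,6-olid-13-oate | CC(C)(C)[Si](C)(C)O[C@H]1CC2=C(C(=O)OCC=C)C(=O)O[C@@H]2/C=C(\C)[C@@H](O[Si](C)(C)C(C)(C)C)C/C=C\1C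
F10 | step 23 | (3S,6R,9S)-3,9-bis[(tert-butyldimethylsilyl)oxy]germacra-1(10)Z,4E,7(11)-trien-12,6-olid-13-oic acid | CC(C)(C)[Si](C)(C)O[C@H]1CC2=C(C(O)=O)C(=O)O[C@@H]2/C=C(\C)[C@@H](O[Si](C)(C)C(C)(C)C)C/C=C\1C
F11 | step 23 | isobutyl carbonic mixed anhydride of F10 | CC(C)(C)[Si](C)(C)O[C@H]1CC2=C(C(=O)OC(=O)OCC(C)C)C(=O)O[C@@H]2/C=C(\C)[C@@H](O[Si](C)(C)C(C)(C)C)C/C=C\1C
F12 | step 23 | (3S,6R,9S)-3,9-bis[(tert-butyldimethylsilyl)oxy]-13-hydroxygermacra-1(10)Z,4E,7(11)-trien-12,6-olide | CC(C)(C)[Si](C)(C)O[C@H]1CC2=C(CO)C(=O)O[C@@H]2/C=C(\C)[C@@H](O[Si](C)(C)C(C)(C)C)C/C=C\1C
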